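## Structural features

The target is a sesquineolignan. Ring A (4-hydroxy-3-methoxyphenyl) is joined through a benzylic CH2 to C2 of a 2,3-disubstituted butane-1,4-diol. C3 of that chain carries a second benzylic CH2 that ends at C5 of a 7-methoxy-2,3-dihydrobenzofuran (benzo ring B fused to dihydrofuran ring C). Ring C bears a hydroxymethyl group at C3 and a second 4-hydroxy-3-methoxyphenyl ring (ring D) at C2.

There are four stereocentres in two adjacent pairs: butanediol C2/C3 (R,R, threo) and ring C C2/C3 (2S,3R, trans). The pairs are insulated from each other by a CH2 and ring B, so neither can steer the other.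

The fragile elements are the two free phenols, four hydroxyl groups that must be told apart, and the O1–C2 bond of ring C. That bond is a para-oxygenated benzylic aryl ether: it ionises in acid and can be cleaved by hydrogenolysis.

The trans ring C pair is the thermodynamically preferred arrangement and is reachable by several closures. The real difficulty is the acyclic threo pair. Its two centres are almost identical (each bears H, CH2OH and CH2Ar), lie far from any directing group, and must be set absolutely in the presence of the ring C pair.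

The key step exploits the fact that butanediol C2 and C3 each carry one CH2OH (C1, C4) and one benzylic CH2. Removing C1 and C4 leaves C2 and C3 as the two carbons of an E-1,4-diarylbut-2-ene. Syn addition of two borons to that alkene creates both centres at once, and a CH2 can then be inserted into the C2–B and the C3–B bond with retention.

## Logic of the disconnections

29 ⇒ 28 ⇒ 27. The O–benzyl bonds on rings A and D and the O–Si bond on the ring C hydroxymethyl are cut last. These ethers are inert to organolithium, boron and palladium chemistry. The silyl group goes before the benzyl groups so that the final step ends with a filtration. The demand is that hydrogenolysis spares O1–C2 of ring C.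

27 ⇒ 26. The two C–O bonds at C1 and C4 are exchanged for C–B bonds. The diol is thus carried in a non-polar, non-acidic form, and the forward step is a stereochemically neutral oxidation of two primary boronates.

26 ⇒ 24 (key). C1–C2 and C3–C4 are cut, which removes one CH2 from between each stereocentre and its boron. The bis(hydroxymethyl) chain collapses to a compound with the symmetry of an alkene adduct. The forward step must insert at both borons, once only at each, with retention at C2 and C3, on a substrate free of electrophilic groups.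

24 ⇒ 21. Both C–B bonds are cut, and the two stereocentres return to a single E double bond. The forward step must be a syn addition with catalyst-controlled face selectivity. The alkene must be geometrically pure, because the Z isomer would give the erythro pair.

21 ⇒ 16 + 20. The C(sp3)–C(sp2) bond between the ring B benzylic carbon and the alkene is cut. This gives one costly and one simple fragment, the simple one carrying boron and the E geometry. The forward coupling of a benzylic electrophile must not move the skipped double bond.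

20 ⇒ 19 ⇒ 18 ⇒ 17. The C–B bond, then the C(sp3)–C(sp) bond, then C–Br are cut. The E geometry comes from syn hydroboration of a terminal alkyne, which is why the alkyne is preferred to an olefination.

16 ⇒ 15 ⇒ 14 ⇒ 13. The benzylic C–Br is traced back to a carboxylate on ring B, which is an inert spectator while ring C is built. The O–Si bond is cut next. The bromide is made last because it is the least stable compound of the sequence.

13 ⇒ 11 (through 12). O1–C2 of ring C is cut. The precursor is an acyclic 1,3-diol in which C3 is already set. C2 is a para-alkoxybenzylic carbinol and will ionise, so its configuration need not survive; the trans relation is dictated by C3. The forward step must unmask the phenol and close the ring without epimerising C3.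

11 ⇒ 10 ⇒ 7 + 8. The future C2–C3 bond of ring C is cut as an aldol bond. The auxiliary in 7 fixes C3 absolutely. The forward step needs a Z enolate and one enolate face.

7 ⇒ 4 + 5, and 4 ⇒ 3 ⇒ 2 ⇒ 1. The N–acyl bond is cut, then the aryl–CH2 bond at the ring B carbon that becomes C3a. Ring B then comes from a cheap tetrasubstituted arene. Its bromine marks C3a, its phenol is O1 and its ester is the future benzylic carbon on C5.

## Other disconnections considered

Alternative 1: The cut is C3–C3a of ring C, made by ring contraction. The (2S)-flavanone A1 (6-bromo-8-methoxy, ring D as its pivalate) would be treated with PhI(OAc)2, H2SO4 and HC(OMe)3. It is enol-etherified in situ and iodinated at C3, and the ring B carbon shifts from the acetalised carbonyl carbon to C3, giving the trans methyl ester A2.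
- In favour: no transition metal and cheap reagents. Ring C and the C3 carbon at the ester level arise in one step. The C2 centre is carried in from A1, so only one centre has to be made asymmetrically beforehand.
- Against: ring D is electron-rich, so its own migration and its oxidation by the iodane compete; this is why it must be deactivated as the pivalate. The strongly acidic medium can open A1 reversibly at O1–C2 and erode the C2 configuration. A2 carries an ester, a pivalate and an aryl bromide, none of which tolerates a chloromethyl carbenoid, so protecting-group exchange and conversion of the bromide into the four-carbon chain must follow.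
- Comparison, structure: it answers only the ring C pair, which the chosen plan sets in steps 4–7, and leaves the acyclic threo pair to other means. It could equally be combined with steps 15–16.
- Comparison, mechanism: it is a cationic 1,2-aryl shift whose outcome depends on relative migratory aptitudes. The 1,2-boronate shift of step 16 has no competing migrating group.
- Comparison, step economy: to an intermediate at the level of 13 it is the equal of the chosen sequence or slightly shorter, and it is the better on reagent cost. It is the weaker on stereochemical security.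

Alternative 2: The cut runs through two bonds of ring C, O1–C2 and C2–C3, in a [4+1] assembly. Under Cs2CO3 the sulfonyl phenol A3 would lose its sulfonyl group to give the o-quinone methide A4. A benzylic sulfonium salt of a chiral sulfide, for instance A5 as the enantiomer required for (2S,3R)-A6, is deprotonated and adds through its benzylic carbon to the exocyclic carbon of A4 (C2–C3). The phenoxide then displaces the sulfide at C2 (O1–C2), giving A6.
- In favour: this is the most convergent option, with both ring C centres formed in one step from two simple halves. A6 already carries the silyl ether and the benzyl ether used in the chosen plan, so ring C needs no redox or protecting steps. The sulfide is recoverable.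
- Against: A4 is an alkyl-substituted o-quinone methide with a β-silyloxy group, and it can tautomerise to a vinyl phenol or lose silanol before it is trapped. The electron-rich benzylic sulfonium centre favours reversible betaine formation, on which both the trans ratio and the enantioselectivity depend. The chiral sulfide is needed in stoichiometric amount.
- Comparison, step economy: it is better than the chosen ring C sequence, reaching the counterpart of 14 in roughly half the steps.
- Comparison, structure: A6 has bromine where 14 has the carboxylate, so the benzylic carbon on C5 must still be introduced. It is equal or slightly worse at that point.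
- Comparison, mechanism: the stereochemical outcome rests on a kinetically delicate betaine collapse. The chosen plan rests on a closed aldol transition state followed by thermodynamic control. It does not address the butanediol pair.

Alternative 3: The cut is C2–C3 of ring C. In the diazo ester A7, O1 already bears the ring D benzyl group. On Rh2(DOSP)4 (divalent rhodium, with the catalyst enantiomer chosen to give A8) the diazo carbon becomes a metal-bound carbene centre, which inserts into the benzylic C–H bond of the ether and closes ring C to the trans lactamide ester A8.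
- In favour: O1–C2 is made by a simple etherification with the same benzylic unit as 18. The C–H bond is activated by oxygen and by the electron-rich arene. The chiral information is catalytic and is reinforced by an inexpensive lactate-derived auxiliary. The closure is a 1,5-insertion, the favoured mode.
- Against: it needs a diazo transfer and the handling of a diazo compound. The auxiliary must be attached and reduced off, as with the oxazolidinone of the chosen plan. Cyclopropanation of ring D and cis/trans leakage are the expected side paths. A8 again carries an aryl bromide and an ester that must be reworked before any carbenoid chemistry.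
- Comparison, step economy: to a ring C intermediate it is about the equal of the chosen sequence.
- Comparison, mechanism and structure: it is the better in catalyst economy and in atom economy of the ring-forming step. It is the weaker in safety and in predictability of the trans/cis outcome, which the chosen plan corrects through reversible ionisation at C2. Like the other two, it leaves the acyclic threo pair to other means.

Key step: step 16

Remarks on the chemistry:
- No error was found in the structures of the key-step precursor and product. Because carbon outranks boron in the CIP rules, both are (2R,3R) in the butane unit, which agrees with syn addition to the E-alkene.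
- Compound 1 is taken as a catalogue compound; it is otherwise one bromination from methyl vanillate.
- (S)-quinap is specified on the assumption that the rhodium–quinap catalyst shows the same facial preference here as with simple trans-1,2-dialkyl alkenes, for which the (S)-ligand is taken to give the (R,R) adduct. If a model alkene shows the opposite sense, the antipodal ligand is used.
- Design choices beyond the outline: pinacol, not catechol, esters enter the key step. Ring B carries a carboxylate, not an aldehyde, until ring C is closed. The alkene geometry is fixed by alkyne hydroboration.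

## Route

Step 1
Reactants: 1 methyl 3-bromo-4-hydroxy-5-methoxybenzoate
Product: 2 methyl 3-bromo-5-methoxy-4-(methoxymethoxy)benzoate
Conditions: MOMCl, i-Pr2NEt, CH2Cl2, 0 °C → rt
Reagents that add atoms: chloromethyl methyl ether (COCCl)
Why: O-alkylation of the acidic, doubly ortho-substituted phenol with an alkoxymethyl chloride (Williamson-type); the MOM acetal survives the organozinc, aldol and hydride steps and leaves in the acid step that closes ring C.

Step 2
Reactants: 2 methyl 3-bromo-5-methoxy-4-(methoxymethoxy)benzoate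
Product: 3 methyl 3-[2-(benzyloxy)-2-oxoethyl]-5-methoxy-4-(methoxymethoxy)benzoate
Conditions: BrCH2CO2Bn, Zn, THF, rt; then 2, Pd2(dba)3 (2 mol%), XPhos (8 mol%), THF, 60 °C
Reagents that add atoms: benzyl bromoacetate (BrCC(=O)OCc1ccccc1)
Why: Negishi-type palladium-catalysed α-arylation of a Reformatsky zinc enolate; the neutral zinc enolate leaves the methyl benzoate and the MOM ether alone, and oxidative addition can occur only at the C–Br bond.

Step 3
Reactants: 3 methyl 3-[2-(benzyloxy)-2-oxoethyl]-5-methoxy-4-(methoxymethoxy)benzoate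
Product: 4 2-[3-methoxy-5-(methoxycarbonyl)-2-(methoxymethoxy)phenyl]acetic acid
Conditions: H2 (1 atm), Pd/C (10%), EtOAc, rt
Reagents that add atoms: none
Why: Hydrogenolysis of the benzyl ester frees the arylacetic acid without acid or base, so the MOM ether stays on (no lactonisation onto the phenol) and the methyl benzoate is untouched.

Step 4
Reactants: 4 2-[3-methoxy-5-(methoxycarbonyl)-2-(methoxymethoxy)phenyl]acetic acid, 5 (4S)-4-benzyl-1,3-oxazolidin-2-one
Product: 7 methyl 3-{2-[(4S)-4-benzyl-2-oxo-1,3-oxazolidin-3-yl]-2-oxoethyl}-5-methoxy-4-(methoxymethoxy)benzoate, via mixed pivalic anhydride 6 (not isolated)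
Conditions: PivCl, Et3N, THF, −20 °C; then 5, LiCl, −20 °C → rt
Reagents that add atoms: none
Why: N-acylation of the Evans oxazolidinone through the mixed pivalic anhydride; the nucleophile attacks the unhindered arylacetyl carbonyl and not the tert-butyl-shielded one.

Step 5
Reactants: 7 methyl 3-{2-[(4S)-4-benzyl-2-oxo-1,3-oxazolidin-3-yl]-2-oxoethyl}-5-methoxy-4-(methoxymethoxy)benzoate, 8 4-(benzyloxy)-3-methoxybenzaldehyde
Product: 10 methyl 3-[(1S,2S)-1-{[(4S)-4-benzyl-2-oxo-1,3-oxazolidin-3-yl]carbonyl}-2-[4-(benzyloxy)-3-methoxyphenyl]-2-hydroxyethyl]-5-methoxy-4-(methoxymethoxy)benzoate, via dibutylboron Z-enolate 9 (not isolated)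
Conditions: Bu2BOTf, i-Pr2NEt, CH2Cl2, 0 °C; 8, −78 → 0 °C; then pH 7 buffer, MeOH, H2O2, 0 °C
Reagents that add atoms: none
Why: Evans syn-aldol reaction: the Z boron enolate adds to the aldehyde through a chair Zimmerman–Traxler transition state on the face away from the benzyl group of the (S)-auxiliary, which sets the α-carbon (the future C3 of ring C) and the carbinol carbon in a syn relation, both S here.

Step 6
Reactants: 10 methyl 3-[(1S,2S)-1-{[(4S)-4-benzyl-2-oxo-1,3-oxazolidin-3-yl]carbonyl}-2-[4-(benzyloxy)-3-methoxyphenyl]-2-hydroxyethyl]-5-methoxy-4-(methoxymethoxy)benzoate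
Product: 11 methyl 3-{(1S,2R)-1-[4-(benzyloxy)-3-methoxyphenyl]-1,3-dihydroxypropan-2-yl}-5-methoxy-4-(methoxymethoxy)benzoate
Conditions: LiBH4, MeOH (2 equiv), THF, 0 °C
Reagents that add atoms: none
Why: Reductive removal of the auxiliary: borohydride attacks the exocyclic imide carbonyl far faster than the electron-rich methyl benzoate at 0 °C, and the α-centre is not enolised (the descriptor changes to R only because CH2OH ranks below the carbinol carbon).

Step 7
Reactants: 11 methyl 3-{(1S,2R)-1-[4-(benzyloxy)-3-methoxyphenyl]-1,3-dihydroxypropan-2-yl}-5-methoxy-4-(methoxymethoxy)benzoate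
Product: 13 methyl (2S,3R)-2-[4-(benzyloxy)-3-methoxyphenyl]-3-(hydroxymethyl)-7-methoxy-2,3-dihydro-1-benzofuran-5-carboxylate, via free phenol diol 12 (not isolated)
Conditions: HCl (6 M aq.), THF–MeOH, rt → 40 °C
Reagents that add atoms: none
Why: Acid removes the MOM acetal and ionises the para-alkoxybenzylic carbinol to a quinone-methide-like cation, which the free phenol traps in a 5-exo closure forming O1–C2 (SN1 etherification, as in phenylcoumaran biosynthesis); attack anti to the C3 substituent, backed by reversible ionisation, gives the trans (2S,3R) ring while C3 is untouched.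

Step 8
Reactants: 13 methyl (2S,3R)-2-[4-(benzyloxy)-3-methoxyphenyl]-3-(hydroxymethyl)-7-methoxy-2,3-dihydro-1-benzofuran-5-carboxylate
Product: 14 methyl (2S,3R)-2-[4-(benzyloxy)-3-methoxyphenyl]-3-{[(tert-butyldimethylsilyl)oxy]methyl}-7-methoxy-2,3-dihydro-1-benzofuran-5-carboxylate
Conditions: TBSCl, imidazole, CH2Cl2, rt
Reagents that add atoms: tert-butyldimethylsilyl chloride (CC(C)(C)[Si](C)(C)Cl)
Why: Silylation of the only free hydroxyl; the TBS ether withstands the aluminium hydride, the bromination, both couplings and the organolithium of the key step.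

Step 9
Reactants: 14 methyl (2S,3R)-2-[4-(benzyloxy)-3-methoxyphenyl]-3-{[(tert-butyldimethylsilyl)oxy]methyl}-7-methoxy-2,3-dihydro-1-benzofuran-5-carboxylate
Product: 15 [(2S,3R)-2-[4-(benzyloxy)-3-methoxyphenyl]-3-{[(tert-butyldimethylsilyl)oxy]methyl}-7-methoxy-2,3-dihydro-1-benzofuran-5-yl]methanol
Conditions: i-Bu2AlH, CH2Cl2, −78 → 0 °C; aq. potassium sodium tartrate
Reagents that add atoms: none
Why: Hydride reduction of the aryl ester to the benzylic alcohol; silyl ether, benzyl ether and ring C are inert to i-Bu2AlH at low temperature.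

Step 10
Reactants: 15 [(2S,3R)-2-[4-(benzyloxy)-3-methoxyphenyl]-3-{[(tert-butyldimethylsilyl)oxy]methyl}-7-methoxy-2,3-dihydro-1-benzofuran-5-yl]methanol
Product: 16 (2S,3R)-2-[4-(benzyloxy)-3-methoxyphenyl]-5-(bromomethyl)-3-{[(tert-butyldimethylsilyl)oxy]methyl}-7-methoxy-2,3-dihydro-1-benzofuran
Conditions: CBr4, PPh3, CH2Cl2, 0 °C
Reagents that add atoms: tetrabromomethane (BrC(Br)(Br)Br)
Why: Appel bromination of the primary benzylic alcohol under neutral conditions; the electron-rich bromide is taken on at once.

Step 11
Reactants: 17 [4-(benzyloxy)-3-methoxyphenyl]methanol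
Product: 18 1-(benzyloxy)-4-(bromomethyl)-2-methoxybenzene
Conditions: PBr3, Et2O, 0 °C
Reagents that add atoms: phosphorus tribromide (BrP(Br)Br)
Why: Conversion of a benzylic alcohol into the bromide through its phosphite ester (SN2 by bromide).

Step 12
Reactants: 18 1-(benzyloxy)-4-(bromomethyl)-2-methoxybenzene
Product: 19 1-(benzyloxy)-2-methoxy-4-(prop-2-yn-1-yl)benzene
Conditions: HC≡CMgBr (3 equiv), CuBr·SMe2 (10 mol%), THF, 0 → 45 °C
Reagents that add atoms: ethynylmagnesium bromide (C#C[Mg]Br)
Why: Copper-catalysed coupling of a benzylic bromide with an alkynyl Grignard reagent; the excess of acetylide suppresses a second alkylation, and the moderate temperature limits propargyl-to-allene isomerisation.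

Step 13
Reactants: 19 1-(benzyloxy)-2-methoxy-4-(prop-2-yn-1-yl)benzene
Product: 20 2-{(1E)-3-[4-(benzyloxy)-3-methoxyphenyl]prop-1-en-1-yl}-4,4,5,5-tetramethyl-1,3,2-dioxaborolane
Conditions: HBpin, Cp2Zr(H)Cl (5 mol%), Et3N (10 mol%), CH2Cl2, rt
Reagents that add atoms: pinacolborane (CC1(C)OBOC1(C)C)
Why: Zirconium-catalysed hydroboration of a terminal alkyne: syn addition with boron at the terminal carbon gives only the E alkenylboronate, which fixes the alkene geometry for step 15.

Step 14
Reactants: 16 (2S,3R)-2-[4-(benzyloxy)-3-methoxyphenyl]-5-(bromomethyl)-3-{[(tert-butyldimethylsilyl)oxy]methyl}-7-methoxy-2,3-dihydro-1-benzofuran, 20 2-{(1E)-3-[4-(benzyloxy)-3-methoxyphenyl]prop-1-en-1-yl}-4,4,5,5-tetramethyl-1,3,2-dioxaborolane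
Product: 21 (2S,3R)-2-[4-(benzyloxy)-3-methoxyphenyl]-5-{(2E)-4-[4-(benzyloxy)-3-methoxyphenyl]but-2-en-1-yl}-3-{[(tert-butyldimethylsilyl)oxy]methyl}-7-methoxy-2,3-dihydro-1-benzofuran
Conditions: Pd(PPh3)4 (5 mol%), K3PO4 (3 M aq.), THF, 55 °C
Reagents that add atoms: none
Why: Suzuki–Miyaura C(sp3)–C(sp2) coupling of a benzylic bromide with an alkenylboronate; transmetalation and reductive elimination retain the E geometry, and mild base and temperature limit migration of the skipped alkene into conjugation.

Step 15
Reactants: 21 (2S,3R)-2-[4-(benzyloxy)-3-methoxyphenyl]-5-{(2E)-4-[4-(benzyloxy)-3-methoxyphenyl]but-2-en-1-yl}-3-{[(tert-butyldimethylsilyl)oxy]methyl}-7-methoxy-2,3-dihydro-1-benzofuran, 22 bis(catecholato)diboron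
Product: 24 2,2'-{(2R,3R)-1-[4-(benzyloxy)-3-methoxyphenyl]-4-[(2S,3R)-2-[4-(benzyloxy)-3-methoxyphenyl]-3-{[(tert-butyldimethylsilyl)oxy]methyl}-7-methoxy-2,3-dihydro-1-benzofuran-5-yl]butane-2,3-diyl}bis(4,4,5,5-tetramethyl-1,3,2-dioxaborolane), via bis(catecholboronate) 23 (not isolated)
Conditions: Rh(acac)(nbd) (5 mol%), (S)-quinap (5 mol%), THF, rt; then pinacol, THF, rt
Reagents that add atoms: pinacol (CC(C)(O)C(C)(C)O)
Why: Rhodium–quinap-catalysed enantioselective syn-diboration of a trans-disubstituted alkene (B–B oxidative addition, migratory insertion, C–B reductive elimination); syn addition to the E alkene gives the threo pair, the ligand selects the face that gives (2R,3R) with no influence from the remote ring C centres, and transesterification with pinacol gives esters stable to chromatography and suited to carbenoid insertion.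

Step 16
Reactants: 24 2,2'-{(2R,3R)-1-[4-(benzyloxy)-3-methoxyphenyl]-4-[(2S,3R)-2-[4-(benzyloxy)-3-methoxyphenyl]-3-{[(tert-butyldimethylsilyl)oxy]methyl}-7-methoxy-2,3-dihydro-1-benzofuran-5-yl]butane-2,3-diyl}bis(4,4,5,5-tetramethyl-1,3,2-dioxaborolane)
Product: 26 2,2'-{(2R,3R)-2-[4-(benzyloxy)-3-methoxybenzyl]-3-{[(2S,3R)-2-[4-(benzyloxy)-3-methoxyphenyl]-3-{[(tert-butyldimethylsilyl)oxy]methyl}-7-methoxy-2,3-dihydro-1-benzofuran-5-yl]methyl}butane-1,4-diyl}bis(4,4,5,5-tetramethyl-1,3,2-dioxaborolane), via bis(chloromethyl)borate complex 25 (not isolated)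
Conditions: BrCH2Cl (3.0 equiv), n-BuLi (2.6 equiv, added last), THF, −78 °C; then → rt, 12 h
Reagents that add atoms: bromochloromethane (ClCBr)
Why: Matteson-type homologation of a vicinal bis(pinacolboronate): n-BuLi exchanges bromine for lithium on BrCH2Cl faster than it attacks anything else, and the LiCH2Cl formed in the presence of 24 is captured at once by each boron to give the bis(borate) 25. On warming, in each borate the secondary carbon (butane C2 or C3) migrates from boron to the adjacent CH2 with loss of chloride, the migrating C–B bond lying antiperiplanar to C–Cl, so that C1–C2 and C3–C4 are formed. The closest known reaction type is the chloromethyllithium homologation of enantioenriched 1,2-bis(boronates) obtained by alkene diboration. No ring is closed and no stereocentre is created: the 1,2-shift is suprafacial at the migrating carbon, so both centres set in step 15 are carried over with retention and remain (2R,3R). The step needs insertion at both borons and only one insertion at each; the first is secured by a small excess of carbenoid generated in situ, the second by the fact that borate formation is complete at −78 °C whereas migration sets in only on warming, by which time free carbenoid has decomposed and cannot attack the primary boronates of 26. The substrate supports this, since 24 carries only benzyl, methyl, silyl and aryl ethers and no carbonyl, halide or O–H that would intercept or consume LiCH2Cl.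

Step 17
Reactants: 26 2,2'-{(2R,3R)-2-[4-(benzyloxy)-3-methoxybenzyl]-3-{[(2S,3R)-2-[4-(benzyloxy)-3-methoxyphenyl]-3-{[(tert-butyldimethylsilyl)oxy]methyl}-7-methoxy-2,3-dihydro-1-benzofuran-5-yl]methyl}butane-1,4-diyl}bis(4,4,5,5-tetramethyl-1,3,2-dioxaborolane)
Product: 27 (2R,3R)-2-[4-(benzyloxy)-3-methoxybenzyl]-3-{[(2S,3R)-2-[4-(benzyloxy)-3-methoxyphenyl]-3-{[(tert-butyldimethylsilyl)oxy]methyl}-7-methoxy-2,3-dihydro-1-benzofuran-5-yl]methyl}butane-1,4-diol
Conditions: H2O2 (30% aq.), NaOH (3 M aq.), THF, 0 °C → rt
Reagents that add atoms: hydrogen peroxide (OO)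
Why: Oxidation of two primary C–B bonds by alkaline peroxide (1,2-shift from boron to oxygen); no stereocentre is involved, and the silyl and benzyl ethers survive the short, cold basic treatment.

Step 18
Reactants: 27 (2R,3R)-2-[4-(benzyloxy)-3-methoxybenzyl]-3-{[(2S,3R)-2-[4-(benzyloxy)-3-methoxyphenyl]-3-{[(tert-butyldimethylsilyl)oxy]methyl}-7-methoxy-2,3-dihydro-1-benzofuran-5-yl]methyl}butane-1,4-diol
Product: 28 (2R,3R)-2-[4-(benzyloxy)-3-methoxybenzyl]-3-{[(2S,3R)-2-[4-(benzyloxy)-3-methoxyphenyl]-3-(hydroxymethyl)-7-methoxy-2,3-dihydro-1-benzofuran-5-yl]methyl}butane-1,4-diol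
Conditions: TBAF, THF, 0 °C → rt
Reagents that add atoms: none
Why: Fluoride-induced cleavage of the primary silyl ether; the benzyl ethers and ring C do not react.

Step 19
Reactants: 28 (2R,3R)-2-[4-(benzyloxy)-3-methoxybenzyl]-3-{[(2S,3R)-2-[4-(benzyloxy)-3-methoxyphenyl]-3-(hydroxymethyl)-7-methoxy-2,3-dihydro-1-benzofuran-5-yl]methyl}butane-1,4-diol
Product: 29 (2R,3R)-2-(4-hydroxy-3-methoxybenzyl)-3-{[(2S,3R)-2-(4-hydroxy-3-methoxyphenyl)-3-(hydroxymethyl)-7-methoxy-2,3-dihydro-1-benzofuran-5-yl]methyl}butane-1,4-diol
Conditions: H2 (1 atm), Pd/C (10%), EtOAc–MeOH, rt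
Reagents that add atoms: none
Why: Hydrogenolysis of the two aryl benzyl ethers in a neutral solvent; aryl benzyl ethers are cleaved well before the cyclic benzylic O1–C2 ether, so the reaction is stopped after uptake of two equivalents of hydrogen.

## Compound list

1 | methyl 3-bromo-4-hydroxy-5-methoxybenzoate | COC(=O)c1cc(Br)c(O)c(OC)c1 | starting material
2 | methyl 3-bromo-5-methoxy-4-(methoxymethoxy)benzoate | COCOc1c(Br)cc(C(=O)OC)cc1OC | intermediate
3 | methyl 3-[2-(benzyloxy)-2-oxoethyl]-5-methoxy-4-(methoxymethoxy)benzoate | COCOc1c(CC(=O)OCc2ccccc2)cc(C(=O)OC)cc1OC | intermediate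
4 | 2-[3-methoxy-5-(methoxycarbonyl)-2-(methoxymethoxy)phenyl]acetic acid | COCOc1c(CC(=O)O)cc(C(=O)OC)cc1OC | intermediate
5 | (4S)-4-benzyl-1,3-oxazolidin-2-one | O=C1N[C@@H](Cc2ccccc2)CO1 | starting material
6 | mixed anhydride of 4 with pivalic acid | COCOc1c(CC(=O)OC(=O)C(C)(C)C)cc(C(=O)OC)cc1OC | intermediate
7 | methyl 3-{2-[(4S)-4-benzyl-2-oxo-1,3-oxazolidin-3-yl]-2-oxoethyl}-5-methoxy-4-(methoxymethoxy)benzoate | COCOc1c(CC(=O)N2[C@@H](Cc3ccccc3)COC2=O)cc(C(=O)OC)cc1OC | intermediate
8 | 4-(benzyloxy)-3-methoxybenzaldehyde | COc1cc(C=O)ccc1OCc1ccccc1 | starting material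
9 | dibutylboron (Z)-enolate of 7 | CCCCB(CCCC)O/C(=C\c1cc(C(=O)OC)cc(OC)c1OCOC)N1[C@@H](Cc2ccccc2)COC1=O | intermediate
10 | methyl 3-[(1S,2S)-1-{[(4S)-4-benzyl-2-oxo-1,3-oxazolidin-3-yl]carbonyl}-2-[4-(benzyloxy)-3-methoxyphenyl]-2-hydroxyethyl]-5-methoxy-4-(methoxymethoxy)benzoate | O=C([C@@H](c1cc(C(=O)OC)cc(OC)c1OCOC)[C@H](O)c1ccc(OCc2ccccc2)c(OC)c1)N1[C@@H](Cc2ccccc2)COC1=O | intermediate
11 | methyl 3-{(1S,2R)-1-[4-(benzyloxy)-3-methoxyphenyl]-1,3-dihydroxypropan-2-yl}-5-methoxy-4-(methoxymethoxy)benzoate | OC[C@@H](c1cc(C(=O)OC)cc(OC)c1OCOC)[C@H](O)c1ccc(OCc2ccccc2)c(OC)c1 | intermediate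
12 | methyl 3-{(1S,2R)-1-[4-(benzyloxy)-3-methoxyphenyl]-1,3-dihydroxypropan-2-yl}-4-hydroxy-5-methoxybenzoate | OC[C@@H](c1cc(C(=O)OC)cc(OC)c1O)[C@H](O)c1ccc(OCc2ccccc2)c(OC)c1 | intermediate
13 | methyl (2S,3R)-2-[4-(benzyloxy)-3-methoxyphenyl]-3-(hydroxymethyl)-7-methoxy-2,3-dihydro-1-benzofuran-5-carboxylate | COC(=O)c1cc(OC)c2c(c1)[C@H](CO)[C@@H](c1ccc(OCc3ccccc3)c(OC)c1)O2 | intermediate
14 | methyl (2S,3R)-2-[4-(benzyloxy)-3-methoxyphenyl]-3-{[(tert-butyldimethylsilyl)oxy]methyl}-7-methoxy-2,3-dihydro-1-benzofuran-5-carboxylate | COC(=O)c1cc(OC)c2c(c1)[C@H](CO[Si](C)(C)C(C)(C)C)[C@@H](c1ccc(OCc3ccccc3)c(OC)c1)O2 | intermediate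
15 | [(2S,3R)-2-[4-(benzyloxy)-3-methoxyphenyl]-3-{[(tert-butyldimethylsilyl)oxy]methyl}-7-methoxy-2,3-dihydro-1-benzofuran-5-yl]methanol | OCc1cc(OC)c2c(c1)[C@H](CO[Si](C)(C)C(C)(C)C)[C@@H](c1ccc(OCc3ccccc3)c(OC)c1)O2 | intermediate
16 | (2S,3R)-2-[4-(benzyloxy)-3-methoxyphenyl]-5-(bromomethyl)-3-{[(tert-butyldimethylsilyl)oxy]methyl}-7-methoxy-2,3-dihydro-1-benzofuran | BrCc1cc(OC)c2c(c1)[C@H](CO[Si](C)(C)C(C)(C)C)[C@@H](c1ccc(OCc3ccccc3)c(OC)c1)O2 | intermediate
17 | [4-(benzyloxy)-3-methoxyphenyl]methanol | COc1cc(CO)ccc1OCc1ccccc1 | starting material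
18 | 1-(benzyloxy)-4-(bromomethyl)-2-methoxybenzene | COc1cc(CBr)ccc1OCc1ccccc1 | intermediate
19 | 1-(benzyloxy)-2-methoxy-4-(prop-2-yn-1-yl)benzene | COc1cc(CC#C)ccc1OCc1ccccc1 | intermediate
20 | 2-{(1E)-3-[4-(benzyloxy)-3-methoxyphenyl]prop-1-en-1-yl}-4,4,5,5-tetramethyl-1,3,2-dioxaborolane | COc1cc(C/C=C/B2OC(C)(C)C(C)(C)O2)ccc1OCc1ccccc1 | intermediate
21 | (2S,3R)-2-[4-(benzyloxy)-3-methoxyphenyl]-5-{(2E)-4-[4-(benzyloxy)-3-methoxyphenyl]but-2-en-1-yl}-3-{[(tert-butyldimethylsilyl)oxy]methyl}-7-methoxy-2,3-dihydro-1-benzofuran | COc1cc(C/C=C/Cc2cc(OC)c3c(c2)[C@H](CO[Si](C)(C)C(C)(C)C)[C@@H](c2ccc(OCc4ccccc4)c(OC)c2)O3)ccc1OCc1ccccc1 | intermediate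
22 | bis(catecholato)diboron | c1ccc2OB(Oc2c1)B1Oc2ccccc2O1 | starting material
23 | 2,2'-{(2R,3R)-1-[4-(benzyloxy)-3-methoxyphenyl]-4-[(2S,3R)-2-[4-(benzyloxy)-3-methoxyphenyl]-3-{[(tert-butyldimethylsilyl)oxy]methyl}-7-methoxy-2,3-dihydro-1-benzofuran-5-yl]butane-2,3-diyl}bis(1,3,2-benzodioxaborole) | COc1cc(C[C@@H](B5Oc6ccccc6O5)[C@H](B5Oc6ccccc6O5)Cc2cc(OC)c3c(c2)[C@H](CO[Si](C)(C)C(C)(C)C)[C@@H](c2ccc(OCc4ccccc4)c(OC)c2)O3)ccc1OCc1ccccc1 | intermediate
24 | 2,2'-{(2R,3R)-1-[4-(benzyloxy)-3-methoxyphenyl]-4-[(2S,3R)-2-[4-(benzyloxy)-3-methoxyphenyl]-3-{[(tert-butyldimethylsilyl)oxy]methyl}-7-methoxy-2,3-dihydro-1-benzofuran-5-yl]butane-2,3-diyl}bis(4,4,5,5-tetramethyl-1,3,2-dioxaborolane) | COc1cc(C[C@@H](B5OC(C)(C)C(C)(C)O5)[C@H](B6OC(C)(C)C(C)(C)O6)Cc2cc(OC)c3c(c2)[C@H](CO[Si](C)(C)C(C)(C)C)[C@@H](c2ccc(OCc4ccccc4)c(OC)c2)O3)ccc1OCc1ccccc1 | intermediate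
25 | dilithium bis[(chloromethyl)borate] of 24 (one ClCH2 added to each boron) | [Li+].[Li+].COc1cc(C[C@@H]([B-]5(CCl)OC(C)(C)C(C)(C)O5)[C@H]([B-]6(CCl)OC(C)(C)C(C)(C)O6)Cc2cc(OC)c3c(c2)[C@H](CO[Si](C)(C)C(C)(C)C)[C@@H](c2ccc(OCc4ccccc4)c(OC)c2)O3)ccc1OCc1ccccc1 | intermediate
26 | 2,2'-{(2R,3R)-2-[4-(benzyloxy)-3-methoxybenzyl]-3-{[(2S,3R)-2-[4-(benzyloxy)-3-methoxyphenyl]-3-{[(tert-butyldimethylsilyl)oxy]methyl}-7-methoxy-2,3-dihydro-1-benzofuran-5-yl]methyl}butane-1,4-diyl}bis(4,4,5,5-tetramethyl-1,3,2-dioxaborolane) | COc1cc(C[C@@H](CB5OC(C)(C)C(C)(C)O5)[C@H](CB6OC(C)(C)C(C)(C)O6)Cc2cc(OC)c3c(c2)[C@H](CO[Si](C)(C)C(C)(C)C)[C@@H](c2ccc(OCc4ccccc4)c(OC)c2)O3)ccc1OCc1ccccc1 | intermediate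
27 | (2R,3R)-2-[4-(benzyloxy)-3-methoxybenzyl]-3-{[(2S,3R)-2-[4-(benzyloxy)-3-methoxyphenyl]-3-{[(tert-butyldimethylsilyl)oxy]methyl}-7-methoxy-2,3-dihydro-1-benzofuran-5-yl]methyl}butane-1,4-diol | COc1cc(C[C@@H](CO)[C@H](CO)Cc2cc(OC)c3c(c2)[C@H](CO[Si](C)(C)C(C)(C)C)[C@@H](c2ccc(OCc4ccccc4)c(OC)c2)O3)ccc1OCc1ccccc1 | intermediate
28 | (2R,3R)-2-[4-(benzyloxy)-3-methoxybenzyl]-3-{[(2S,3R)-2-[4-(benzyloxy)-3-methoxyphenyl]-3-(hydroxymethyl)-7-methoxy-2,3-dihydro-1-benzofuran-5-yl]methyl}butane-1,4-diol | COc1cc(C[C@@H](CO)[C@H](CO)Cc2cc(OC)c3c(c2)[C@H](CO)[C@@H](c2ccc(OCc4ccccc4)c(OC)c2)O3)ccc1OCc1ccccc1 | intermediate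
29 | (2R,3R)-2-(4-hydroxy-3-methoxybenzyl)-3-{[(2S,3R)-2-(4-hydroxy-3-methoxyphenyl)-3-(hydroxymethyl)-7-methoxy-2,3-dihydro-1-benzofuran-5-yl]methyl}butane-1,4-diol | COc1cc(C[C@@H](CO)[C@H](CO)Cc2cc(OC)c3c(c2)[C@H](CO)[C@@H](c2ccc(O)c(OC)c2)O3)ccc1O | target

## Step count and least certain steps

Total step count: 19. Longest linear sequence: 16 (steps 1–10 and 14–19); steps 11–13 form the convergent branch.

Step 16 (key step). The most likely failures are incomplete insertion at the second, more hindered boron, and a further insertion into a primary C–B bond of the product if carbenoid survives into the migration phase. The fallback runs from 24 back to 26 as a two-stage homologation. LiCHCl2 (from CH2Cl2 and n-BuLi, THF, −100 °C; then ZnCl2, warm) should give the bis(α-chloroalkylboronate) F1 as a mixture of epimers at the two CHCl carbons. LiBHEt3 (THF, −78 °C → rt) should then deliver hydride to each boron, the hydride migrating with loss of chloride to give 26. The CHCl centres disappear and C2/C3 are again untouched.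

Step 15. The likely failures are poor facial discrimination, since both alkene substituents are benzylic CH2 groups and nearly alike, and β-hydride elimination from the alkylrhodium intermediate, which would lead to alkene migration and mono-borylated material. The fallback runs from 21 back to 24 without a chiral catalyst. Pt(dba)2 (zerovalent platinum, 3 mol%) with B2pin2 in toluene at 50 °C adds the two borons syn and should give 24 directly together with its (2S,3S)-diastereomer F2. The ring C centres make the two products diastereomers, so they are separated by preparative chromatography on a chiral stationary phase and F2 is discarded.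

Step 14. The likely failures are migration of the skipped double bond into conjugation with ring A or ring B through palladium hydride species, and loss of the labile benzylic bromide by hydrolysis or homocoupling. The fallback runs from 16 and 19 back to 21 as a Negishi coupling with the polarity reversed. 16 is converted with Zn dust and LiCl (THF, rt) into the benzylic zinc bromide F3. 19 is hydrozirconated with Cp2Zr(H)Cl and iodinated with I2 to the (E)-alkenyl iodide F4. The two are joined with Pd(PPh3)4 in THF at rt without base.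

Step 7. The likely failures are incomplete trans selectivity in the ring closure, and diversion of the benzylic cation by the protic solvent or by another electron-rich arene before the MOM group has left. The fallback runs from 11 back to 14, and step 8 then falls away. The primary alcohol is silylated first (TBSCl, imidazole, CH2Cl2, 0 °C) to give the mono-silyl ether F5. B-Bromocatecholborane (CH2Cl2, −78 °C) then cleaves the MOM ether and turns the benzylic alcohol into the benzylic bromide F6 in an aprotic medium. Aqueous NaHCO3 closes ring C by displacement of bromide by the phenol, the ionisable benzylic position again letting C3 dictate the trans relation.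

Step 12. The likely failures are base-induced isomerisation of the propargyl arene to the allene and a second alkylation of the acetylide, both of which would contaminate the alkenylboronate. The fallback runs from 18 back to 21 and avoids the alkyne. 18 is converted (Zn dust, LiCl, THF) into the benzylic zinc bromide F7. F7 is coupled (Pd(PPh3)4, THF, rt) with commercial (E)-(2-bromoethenyl)boronic acid MIDA ester to give the (E)-alkenyl MIDA boronate F8. F8 replaces 20 in step 14 under slow-release conditions (K3PO4 aq., dioxane, 60 °C).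

## Further compounds

F1 | step 16 | 2,2'-bis(pinacolboronate) of the (2R,3R)-1,4-dichloro-2-[4-(benzyloxy)-3-methoxybenzyl]-3-(dihydrobenzofuran-5-ylmethyl)butane-1,4-diyl unit (substituents as in 26, epimers at both CHCl) | COc1cc(C[C@@H](C(Cl)B5OC(C)(C)C(C)(C)O5)[C@H](C(Cl)B6OC(C)(C)C(C)(C)O6)Cc2cc(OC)c3c(c2)[C@H](CO[Si](C)(C)C(C)(C)C)[C@@H](c2ccc(OCc4ccccc4)c(OC)c2)O3)ccc1OCc1ccccc1
F2 | step 15 | (2S,3S)-diastereomer of 24 in the butane-2,3-diyl unit | COc1cc(C[C@H](B5OC(C)(C)C(C)(C)O5)[C@@H](B6OC(C)(C)C(C)(C)O6)Cc2cc(OC)c3c(c2)[C@H](CO[Si](C)(C)C(C)(C)C)[C@@H](c2ccc(OCc4ccccc4)c(OC)c2)O3)ccc1OCc1ccccc1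
F3 | step 14 | {[(2S,3R)-2-[4-(benzyloxy)-3-methoxyphenyl]-3-{[(tert-butyldimethylsilyl)oxy]methyl}-7-methoxy-2,3-dihydro-1-benzofuran-5-yl]methyl}zinc bromide | Br[Zn]Cc1cc(OC)c2c(c1)[C@H](CO[Si](C)(C)C(C)(C)C)[C@@H](c1ccc(OCc3ccccc3)c(OC)c1)O2
F4 | step 14 | 1-(benzyloxy)-4-[(2E)-3-iodoprop-2-en-1-yl]-2-methoxybenzene | COc1cc(C/C=C/I)ccc1OCc1ccccc1
F5 | step 7 | methyl 3-{(1S,2R)-1-[4-(benzyloxy)-3-methoxyphenyl]-3-[(tert-butyldimethylsilyl)oxy]-1-hydroxypropan-2-yl}-5-methoxy-4-(methoxymethoxy)benzoate | CC(C)(C)[Si](C)(C)OC[C@@H](c1cc(C(=O)OC)cc(OC)c1OCOC)[C@H](O)c1ccc(OCc2ccccc2)c(OC)c1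
F6 | step 7 | methyl 3-{(2R)-1-[4-(benzyloxy)-3-methoxyphenyl]-1-bromo-3-[(tert-butyldimethylsilyl)oxy]propan-2-yl}-4-hydroxy-5-methoxybenzoate (either configuration at CHBr) | CC(C)(C)[Si](C)(C)OC[C@@H](c1cc(C(=O)OC)cc(OC)c1O)C(Br)c1ccc(OCc2ccccc2)c(OC)c1
F7 | step 12 | [4-(benzyloxy)-3-methoxybenzyl]zinc bromide | Br[Zn]Cc1ccc(OCc2ccccc2)c(OC)c1
F8 | step 12 | (E)-3-[4-(benzyloxy)-3-methoxyphenyl]prop-1-en-1-ylboronic acid MIDA ester | C[N+]12CC(=O)O[B-]1(/C=C/Cc3ccc(OCc4ccccc4)c(OC)c3)OC(=O)C2
A1 | alternative 1 | (2S)-6-bromo-8-methoxy-2-[3-methoxy-4-(pivaloyloxy)phenyl]chroman-4-one | O=C1C[C@@H](c2ccc(OC(=O)C(C)(C)C)c(OC)c2)Oc2c(OC)cc(Br)cc12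
A2 | alternative 1 | methyl (2S,3S)-5-bromo-7-methoxy-2-[3-methoxy-4-(pivaloyloxy)phenyl]-2,3-dihydro-1-benzofuran-3-carboxylate | Brc1cc(OC)c2c(c1)[C@H](C(=O)OC)[C@@H](c1ccc(OC(=O)C(C)(C)C)c(OC)c1)O2
A3 | alternative 2 | 4-bromo-2-{2-[(tert-butyldimethylsilyl)oxy]-1-[(4-methylphenyl)sulfonyl]ethyl}-6-methoxyphenol | COc1cc(Br)cc(C(CO[Si](C)(C)C(C)(C)C)S(=O)(=O)c2ccc(C)cc2)c1O
A4 | alternative 2 | 4-bromo-6-{2-[(tert-butyldimethylsilyl)oxy]ethylidene}-2-methoxycyclohexa-2,4-dien-1-one | O=C1C(OC)=CC(Br)=CC1=CCO[Si](C)(C)C(C)(C)C
A5 | alternative 2 | trans-1-[4-(benzyloxy)-3-methoxybenzyl]-2,5-dimethylthiolan-1-ium trifluoromethanesulfonate (one enantiomer, its configuration not encoded in the SMILES) | CC1CCC(C)[S+]1Cc1ccc(OCc2ccccc2)c(OC)c1.[O-]S(=O)(=O)C(F)(F)F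
A6 | alternative 2 | (2S,3R)-2-[4-(benzyloxy)-3-methoxyphenyl]-5-bromo-3-{[(tert-butyldimethylsilyl)oxy]methyl}-7-methoxy-2,3-dihydro-1-benzofuran | Brc1cc(OC)c2c(c1)[C@H](CO[Si](C)(C)C(C)(C)C)[C@@H](c1ccc(OCc3ccccc3)c(OC)c1)O2
A7 | alternative 3 | (2S)-1-oxo-1-(pyrrolidin-1-yl)propan-2-yl 2-{2-[(4-benzyloxy-3-methoxybenzyl)oxy]-5-bromo-3-methoxyphenyl}-2-diazoacetate | [N-]=[N+]=C(C(=O)O[C@@H](C)C(=O)N1CCCC1)c1cc(Br)cc(OC)c1OCc1ccc(OCc2ccccc2)c(OC)c1
A8 | alternative 3 | (2S)-1-oxo-1-(pyrrolidin-1-yl)propan-2-yl (2S,3S)-2-[4-(benzyloxy)-3-methoxyphenyl]-5-bromo-7-methoxy-2,3-dihydro-1-benzofuran-3-carboxylate | Brc1cc(OC)c2c(c1)[C@H](C(=O)O[C@@H](C)C(=O)N1CCCC1)[C@@H](c1ccc(OCc3ccccc3)c(OC)c1)O2
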